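**Plan**
1. Disconnections, latest first: the quinone C–N bond (amine for methoxide), the quinone back to a 2,3,5,6-tetramethoxyaryl ring, the C5=C6 olefin back to a C6 ketone, then C8–C9 (ring B), C6–C7 (propenyl onto a C5 aldehyde), C9–C10 (alkenyl conjugate addition) and aryl–C11.
2. Enabling feature: in ring B the quaternary C9 (methyl and C11H2Ar) lies next to C8 (CHMe). The C9 methyl is the hydrogen adduct of a C9=CH2 olefin, so hydrogen-atom transfer makes C9 a tertiary radical, and C8 can accept it as the β-carbon of a C6 enone whose oxygen is later exchanged for the C5=C6 double bond.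
3. Forward order: ring A is bought as 2,2-dimethylcyclohexanone; the C10 arm (carrying the arene) and the C5 crotonoyl arm are attached; ring B closes in step 8; the ketone becomes the Δ5 olefin; the quinone is unveiled, hydrolysed and aminated last.
4. Stereochemistry: C10 comes from an L-tert-leucine ester auxiliary (chelate-controlled 1,4-addition). C5 is kept trans by equilibration and ends sp2. C8 and C9 are relayed from C10 through the chair transition state of the ring closure.

Key step: step 8

Numbering: terpenoid numbering is used for the decalin (C4 = CMe2, C5/C10 = ring fusion, C6 = carbonyl carbon, C8 = CHMe, C9 = quaternary carbon, C11 = benzylic CH2); Ar = 2,3,5,6-tetramethoxyphenyl.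
Assumption: the sense of induction in step 5 is taken from the accepted chelate model for tert-leucine ester aldimines (magnesium held by N and the ester C=O, transfer to the s-cis enimine opposite the tert-butyl group), which for the (S)-auxiliary predicts the required (R)-C10 in 14; if the opposite sense were found, the (R)-auxiliary would be used.

**Step 1**
Reactants: 1 2,2-dimethylcyclohexanone; 2 2,4,6-triisopropylbenzenesulfonohydrazide
Product: 3 (E)-N'-(2,2-dimethylcyclohexylidene)-2,4,6-triisopropylbenzenesulfonohydrazide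
Conditions: MeOH, cat. HCl, rt
Reagents that add atoms: none
Why: Acid-catalysed hydrazone condensation, in which the sulfonamide arm settles anti to the quaternary carbon and therefore over the only α-CH2, as the following Shapiro reaction requires.

**Step 2**
Reactants: 3 (E)-N'-(2,2-dimethylcyclohexylidene)-2,4,6-triisopropylbenzenesulfonohydrazide
Product: 5 6,6-dimethylcyclohex-1-ene-1-carbaldehyde, via vinyllithium 4 (not isolated)
Conditions: n-BuLi (2.2 equiv), THF, −78 → 0 °C; DMF, −78 °C → rt; H2O
Reagents that add atoms: N,N-dimethylformamide, CN(C)C=O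
Why: Shapiro reaction (double deprotonation, loss of sulfinate and N2) gives the vinyllithium at the former carbonyl carbon, with the single α-CH2 fixing the regiochemistry, and DMF formylates it.

**Step 3**
Reactants: 5 6,6-dimethylcyclohex-1-ene-1-carbaldehyde; 6 tert-butyl (S)-2-amino-3,3-dimethylbutanoate (L-tert-leucine tert-butyl ester, free base)
Product: 7 tert-butyl (S)-2-{(E)-[(6,6-dimethylcyclohex-1-en-1-yl)methylidene]amino}-3,3-dimethylbutanoate
Conditions: 4 Å molecular sieves, toluene, rt; used crude
Reagents that add atoms: none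
Why: Imine condensation driven by removal of water under neutral conditions that do not enolise the auxiliary stereocentre.

**Step 4**
Reactants: 8 1,2,4,5-tetramethoxybenzene; 9 2,3-dibromoprop-1-ene
Product: 11 3-(2-bromoprop-2-en-1-yl)-1,2,4,5-tetramethoxybenzene, via aryllithium 10 (not isolated)
Conditions: n-BuLi, THF, 0 °C → rt; CuI (10 mol %), 9, −78 °C → rt
Reagents that add atoms: none
Why: Directed ortho-lithiation at the position flanked by two methoxy groups, then copper-catalysed allylic substitution at the allylic bromide, the vinylic bromide staying intact.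

**Step 5**
Reactants: 7 tert-butyl (S)-2-{(E)-[(6,6-dimethylcyclohex-1-en-1-yl)methylidene]amino}-3,3-dimethylbutanoate; 11 3-(2-bromoprop-2-en-1-yl)-1,2,4,5-tetramethoxybenzene
Product: 14 (1S,2R)-6,6-dimethyl-2-[3-(2,3,5,6-tetramethoxyphenyl)prop-1-en-2-yl]cyclohexane-1-carbaldehyde, via alkenylmagnesium bromide 12 (not isolated), via magnesium aza-enolate 13 (not isolated)
Conditions: 11 (2 equiv), Mg, THF, 45 °C; 7, THF, −45 °C; aq. citric acid, rt; NaOMe (cat.), MeOH, rt
Reagents that add atoms: water, O
Why: Chiral-auxiliary conjugate addition of a Grignard reagent to an α,β-unsaturated aldimine, in which the N/ester-carbonyl magnesium chelate delivers the alkenyl group to C10 of the s-cis enimine opposite the tert-butyl group (C10 set as R), acid hydrolysis releases the aldehyde and the auxiliary, and methoxide equilibration at C5 should lead to the trans diequatorial aldehyde (any cis epimer being separable and recycled).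

**Step 6**
Reactants: 14 (1S,2R)-6,6-dimethyl-2-[3-(2,3,5,6-tetramethoxyphenyl)prop-1-en-2-yl]cyclohexane-1-carbaldehyde; 15 (E)-1-bromoprop-1-ene
Product: 17 (E)-1-{(1S,2R)-6,6-dimethyl-2-[3-(2,3,5,6-tetramethoxyphenyl)prop-1-en-2-yl]cyclohexyl}but-2-en-1-ol (both carbinol epimers), via (E)-prop-1-enyllithium 16 (not isolated)
Conditions: 15, t-BuLi (2 equiv), Et2O, −78 °C; then 14, −78 → −20 °C; H2O
Reagents that add atoms: none
Why: Bromine–lithium exchange with retention of the (E)-geometry, then 1,2-addition of the alkenyllithium to the hindered aldehyde at low temperature; the carbinol centre need not be controlled because step 7 removes it.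

**Step 7**
Reactants: 17 (E)-1-{(1S,2R)-6,6-dimethyl-2-[3-(2,3,5,6-tetramethoxyphenyl)prop-1-en-2-yl]cyclohexyl}but-2-en-1-ol
Product: 18 (E)-1-{(1S,2R)-6,6-dimethyl-2-[3-(2,3,5,6-tetramethoxyphenyl)prop-1-en-2-yl]cyclohexyl}but-2-en-1-one
Conditions: Dess–Martin periodinane, CH2Cl2, 0 °C → rt
Reagents that add atoms: none
Why: Dess–Martin oxidation of a secondary allylic alcohol under non-basic conditions that leave C5, the (E)-olefin and the 1,1-disubstituted olefin untouched.

**Step 8**
Reactants: 18 (E)-1-{(1S,2R)-6,6-dimethyl-2-[3-(2,3,5,6-tetramethoxyphenyl)prop-1-en-2-yl]cyclohexyl}but-2-en-1-one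
Product: 19 (3S,4R,4aR,8aS)-3,4,8,8-tetramethyl-4-[(2,3,5,6-tetramethoxyphenyl)methyl]octahydronaphthalen-1(2H)-one (trans-fused; terpenoid numbering 5S,8S,9R,10R)
Conditions: Fe(acac)3 (30 mol %), PhSiH3 (2.5 equiv), EtOH/(CH2OH)2 5:1, 0.02 M, 60 °C
Reagents that add atoms: none
Why: An iron hydride formed from Fe(acac)3 and PhSiH3 transfers a hydrogen atom to the terminal CH2 of the electron-rich 1,1-disubstituted olefin, creating the C9 methyl and a nucleophilic tertiary C9 radical that adds to the electron-poor β-carbon C8 of the enone; the α-keto radical is then reduced by Fe(II) and protonated at C7 by ethanol. The closest known reaction type is the iron-hydride reductive olefin coupling (hydrogen-atom-transfer Giese addition) in its intramolecular form. Ring B closes 6-endo-trig, since the 5-exo alternative (attack at C7) is polarity-mismatched and would leave an unstabilised secondary radical. C8 is controlled by the (E)-olefin: its methyl stays anti to C6 as C8 pyramidalises and so becomes equatorial (β) in the chair transition state that the trans-diequatorial arms on ring A impose. C9 is controlled in the same chair: the site that becomes axial is gauche to both C1 and C5 and syn-axial to H5, so the methyl should take it while the bulkier arylmethyl group goes equatorial next to H10. The step needs Me/CH2Ar discrimination at C9 and hydrogen-atom transfer to the donor olefin before the enone; the size difference and the electron-rich olefin secure these, and C5 stays trans because the trans-fused α-keto ring fusion is the stable one.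

**Step 9**
Reactants: 19 (3S,4R,4aR,8aS)-3,4,8,8-tetramethyl-4-[(2,3,5,6-tetramethoxyphenyl)methyl]octahydronaphthalen-1(2H)-one
Product: 20 (1S,3S,4R,4aR,8aS)-3,4,8,8-tetramethyl-4-[(2,3,5,6-tetramethoxyphenyl)methyl]decahydronaphthalen-1-ol (axial 6α-alcohol)
Conditions: L-Selectride, THF, −78 °C; H2O
Reagents that add atoms: none
Why: Reduction with a bulky trialkylborohydride along the equatorial trajectory on the β-face, the axial path being blocked by the syn-axial C4 methyl, should give the axial alcohol (new C6 centre, S).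

**Step 10**
Reactants: 20 (1S,3S,4R,4aR,8aS)-3,4,8,8-tetramethyl-4-[(2,3,5,6-tetramethoxyphenyl)methyl]decahydronaphthalen-1-ol
Product: 21 3-{[(1R,2S,8aS)-1,2,5,5-tetramethyl-1,2,3,5,6,7,8,8a-octahydronaphthalen-1-yl]methyl}-1,2,4,5-tetramethoxybenzene
Conditions: SOCl2, pyridine, 0 °C
Reagents that add atoms: none
Why: E2 dehydration through the chlorosulfite, in which the axial leaving group is antiperiplanar to the axial tertiary C5–H and Zaitsev orientation should give the more substituted Δ5 olefin, while the basic medium suppresses ionisation and methyl migration.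

**Step 11**
Reactants: 21 3-{[(1R,2S,8aS)-1,2,5,5-tetramethyl-1,2,3,5,6,7,8,8a-octahydronaphthalen-1-yl]methyl}-1,2,4,5-tetramethoxybenzene
Product: 22 2,5-dimethoxy-3-{[(1R,2S,8aS)-1,2,5,5-tetramethyl-1,2,3,5,6,7,8,8a-octahydronaphthalen-1-yl]methyl}cyclohexa-2,5-diene-1,4-dione
Conditions: (NH4)2Ce(NO3)6 (2.5 equiv), MeCN/H2O 2:1, 0 °C
Reagents that add atoms: water, O
Why: Cerium(IV) oxidative demethylation of a para-dimethoxyarene (water attacks the ipso carbons, methanol leaves); either para pair gives the same 3-alkyl-2,5-dimethoxyquinone and the isolated trisubstituted olefin should survive at 0 °C.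

**Step 12**
Reactants: 22 2,5-dimethoxy-3-{[(1R,2S,8aS)-1,2,5,5-tetramethyl-1,2,3,5,6,7,8,8a-octahydronaphthalen-1-yl]methyl}cyclohexa-2,5-diene-1,4-dione
Product: 23 2-hydroxy-5-methoxy-3-{[(1R,2S,8aS)-1,2,5,5-tetramethyl-1,2,3,5,6,7,8,8a-octahydronaphthalen-1-yl]methyl}cyclohexa-2,5-diene-1,4-dione
Conditions: 2 M aq. KOH, MeOH, rt; then 1 M HCl
Reagents that add atoms: potassium hydroxide, [K+].[OH-]
Why: Addition–elimination of hydroxide on a vinylogous ester (methoxyquinone saponification), which in 3-alkyl-2,5-dimethoxybenzoquinones replaces the methoxy group next to the alkyl branch.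

**Step 13**
Reactants: 23 2-hydroxy-5-methoxy-3-{[(1R,2S,8aS)-1,2,5,5-tetramethyl-1,2,3,5,6,7,8,8a-octahydronaphthalen-1-yl]methyl}cyclohexa-2,5-diene-1,4-dione; 24 3-methylbutan-1-amine
Product: 25 nakijiquinone M
Conditions: 24 (3 equiv), EtOH, rt
Reagents that add atoms: none
Why: Addition–elimination of the primary amine at the remaining vinylogous ester carbon (quinone C5), the deprotonated C2 hydroxyl being inert to substitution.

**Compound list**
1 | 2,2-dimethylcyclohexanone | CC1(C)CCCCC1=O | starting material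
2 | 2,4,6-triisopropylbenzenesulfonohydrazide | CC(C)c1cc(C(C)C)c(S(=O)(=O)NN)c(C(C)C)c1 | starting material
3 | (E)-N'-(2,2-dimethylcyclohexylidene)-2,4,6-triisopropylbenzenesulfonohydrazide | CC(C)c1cc(C(C)C)c(S(=O)(=O)N/N=C2\CCCCC2(C)C)c(C(C)C)c1 | intermediate
4 | (6,6-dimethylcyclohex-1-en-1-yl)lithium | [Li]C1=CCCCC1(C)C | intermediate (not isolated)
5 | 6,6-dimethylcyclohex-1-ene-1-carbaldehyde | O=CC1=CCCCC1(C)C | intermediate
6 | tert-butyl (S)-2-amino-3,3-dimethylbutanoate | CC(C)(C)OC(=O)[C@@H](N)C(C)(C)C | starting material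
7 | tert-butyl (S)-2-{(E)-[(6,6-dimethylcyclohex-1-en-1-yl)methylidene]amino}-3,3-dimethylbutanoate | CC(C)(C)OC(=O)[C@@H](/N=C/C1=CCCCC1(C)C)C(C)(C)C | intermediate
8 | 1,2,4,5-tetramethoxybenzene | COc1cc(OC)c(OC)cc1OC | starting material
9 | 2,3-dibromoprop-1-ene | C=C(Br)CBr | starting material
10 | (2,3,5,6-tetramethoxyphenyl)lithium | [Li]c1c(OC)c(OC)cc(OC)c1OC | intermediate (not isolated)
11 | 3-(2-bromoprop-2-en-1-yl)-1,2,4,5-tetramethoxybenzene | C=C(Br)Cc1c(OC)c(OC)cc(OC)c1OC | intermediate
12 | [3-(2,3,5,6-tetramethoxyphenyl)prop-1-en-2-yl]magnesium bromide | C=C([Mg]Br)Cc1c(OC)c(OC)cc(OC)c1OC | intermediate (not isolated)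
13 | bromomagnesium aza-enolate of the 1,4-adduct (N-magnesio enamine, C=C geometry not defined, C10 set) | Br[Mg]N([C@H](C(=O)OC(C)(C)C)C(C)(C)C)C=C1C(C)(C)CCC[C@H]1C(=C)Cc1c(OC)c(OC)cc(OC)c1OC | intermediate (not isolated)
14 | (1S,2R)-6,6-dimethyl-2-[3-(2,3,5,6-tetramethoxyphenyl)prop-1-en-2-yl]cyclohexane-1-carbaldehyde | C=C(Cc1c(OC)c(OC)cc(OC)c1OC)[C@@H]1CCCC(C)(C)[C@H]1C=O | intermediate
15 | (E)-1-bromoprop-1-ene | C/C=C/Br | starting material
16 | (E)-prop-1-en-1-yllithium | C/C=C/[Li] | intermediate (not isolated)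
17 | (E)-1-{(1S,2R)-6,6-dimethyl-2-[3-(2,3,5,6-tetramethoxyphenyl)prop-1-en-2-yl]cyclohexyl}but-2-en-1-ol (carbinol epimers) | C=C(Cc1c(OC)c(OC)cc(OC)c1OC)[C@@H]1CCCC(C)(C)[C@H]1C(O)/C=C/C | intermediate
18 | (E)-1-{(1S,2R)-6,6-dimethyl-2-[3-(2,3,5,6-tetramethoxyphenyl)prop-1-en-2-yl]cyclohexyl}but-2-en-1-one | C=C(Cc1c(OC)c(OC)cc(OC)c1OC)[C@@H]1CCCC(C)(C)[C@H]1C(=O)/C=C/C | intermediate
19 | (3S,4R,4aR,8aS)-3,4,8,8-tetramethyl-4-[(2,3,5,6-tetramethoxyphenyl)methyl]octahydronaphthalen-1(2H)-one | COc1cc(OC)c(OC)c(C[C@@]2(C)[C@@H]3CCCC(C)(C)[C@H]3C(=O)C[C@@H]2C)c1OC | intermediate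
20 | (1S,3S,4R,4aR,8aS)-3,4,8,8-tetramethyl-4-[(2,3,5,6-tetramethoxyphenyl)methyl]decahydronaphthalen-1-ol | COc1cc(OC)c(OC)c(C[C@@]2(C)[C@@H]3CCCC(C)(C)[C@H]3[C@@H](O)C[C@@H]2C)c1OC | intermediate
21 | 3-{[(1R,2S,8aS)-1,2,5,5-tetramethyl-1,2,3,5,6,7,8,8a-octahydronaphthalen-1-yl]methyl}-1,2,4,5-tetramethoxybenzene | COc1cc(OC)c(OC)c(C[C@@]2(C)[C@@H]3CCCC(C)(C)C3=CC[C@@H]2C)c1OC | intermediate
22 | 2,5-dimethoxy-3-{[(1R,2S,8aS)-1,2,5,5-tetramethyl-1,2,3,5,6,7,8,8a-octahydronaphthalen-1-yl]methyl}cyclohexa-2,5-diene-1,4-dione | COC1=CC(=O)C(OC)=C(C[C@@]2(C)[C@@H]3CCCC(C)(C)C3=CC[C@@H]2C)C1=O | intermediate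
23 | 2-hydroxy-5-methoxy-3-{[(1R,2S,8aS)-1,2,5,5-tetramethyl-1,2,3,5,6,7,8,8a-octahydronaphthalen-1-yl]methyl}cyclohexa-2,5-diene-1,4-dione | COC1=CC(=O)C(O)=C(C[C@@]2(C)[C@@H]3CCCC(C)(C)C3=CC[C@@H]2C)C1=O | intermediate
24 | 3-methylbutan-1-amine | CC(C)CCN | starting material
25 | nakijiquinone M, 2-hydroxy-5-[(3-methylbutyl)amino]-3-{[(1R,2S,8aS)-1,2,5,5-tetramethyl-1,2,3,5,6,7,8,8a-octahydronaphthalen-1-yl]methyl}cyclohexa-2,5-diene-1,4-dione | CC(C)CCNC1=CC(=O)C(O)=C(C[C@@]2(C)[C@@H]3CCCC(C)(C)C3=CC[C@@H]2C)C1=O | target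

**Totals**
Total steps: 13. Longest linear sequence: 12 steps (steps 1–3 and 5–13, from 2,2-dimethylcyclohexanone); step 4 is a one-step side branch.

**Steps most likely to fail**

Step 8. The tertiary radical may be quenched before it closes the ring (net hydrogenation of the olefin or its isomerisation toward the benzylic position), the metal hydride may reduce the enone, or the methyl and arylmethyl groups at C9 may be discriminated poorly at 60 °C. The fallback makes the same C9 radical from a tertiary alkyl oxalate under visible-light photoredox catalysis at room temperature, with no metal hydride present while the enone is in the molecule. It sets out from 17. Mukaiyama hydration (Co(acac)2 cat., PhSiH3, O2, i-PrOH) should convert only the 1,1-disubstituted olefin into the tertiary alcohol, giving the diol F1. MnO2 in CH2Cl2 oxidises the allylic alcohol alone to the hydroxy enone F2. Methyl chlorooxoacetate with Et3N and DMAP acylates the tertiary alcohol to the methyl oxalate F3, and one equivalent of aqueous CsOH in THF gives the caesium oxalate F4. Irradiation with blue LEDs in the presence of Ir[dF(CF3)ppy]2(dtbbpy)PF6 in DME/DMF/H2O at rt should expel two molecules of CO2, and the C9 radical then undergoes the same 6-endo Giese closure, so the route is rejoined at 19.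

Step 10. The base may remove the secondary C7 hydrogen instead of the hindered tertiary C5 hydrogen (Δ6 olefin), or the crowded chlorosulfite may ionise and let a C4 methyl migrate. The fallback replaces the E2 elimination by a carbene 1,2-hydrogen shift and bypasses 20. It sets out from 19, which is condensed with p-toluenesulfonohydrazide (cat. TsOH, EtOH, reflux) to the tosylhydrazone F5. Aprotic Bamford–Stevens conditions (NaOMe, diglyme, 160 °C) generate the C6 carbene, which is expected to take the tertiary C5 hydrogen and give the more substituted olefin, so the route is rejoined at 21.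

Step 5. Facial selectivity in the alkenyl transfer may be eroded, because the α-branched alkenyl group is bulkier than the usual nucleophiles in this auxiliary chemistry, which would leave 14 of low enantiomeric purity. The fallback relies on separation of covalent diastereomers instead of auxiliary induction. It sets out from 14, which is reduced (NaBH4, MeOH) to the primary alcohol F6. Esterification with (S)-2-methoxy-2-phenylacetic acid (DCC, DMAP, CH2Cl2) gives diastereomeric esters, from which the (S)-O-methylmandelate ester F7 of the wanted enantiomer is separated by chromatography or crystallisation. Saponification (NaOH, MeOH/H2O) returns F6 as a single enantiomer, and Dess–Martin oxidation followed by brief methoxide equilibration rejoins the route at 14.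

**Further compounds**
F1 | step 8 | (E)-1-{(1S,2R)-2-[2-hydroxy-1-(2,3,5,6-tetramethoxyphenyl)propan-2-yl]-6,6-dimethylcyclohexyl}but-2-en-1-ol (epimers at both carbinol carbons) | CC(O)(Cc1c(OC)c(OC)cc(OC)c1OC)[C@@H]1CCCC(C)(C)[C@H]1C(O)/C=C/C
F2 | step 8 | (E)-1-{(1S,2R)-2-[2-hydroxy-1-(2,3,5,6-tetramethoxyphenyl)propan-2-yl]-6,6-dimethylcyclohexyl}but-2-en-1-one | CC(O)(Cc1c(OC)c(OC)cc(OC)c1OC)[C@@H]1CCCC(C)(C)[C@H]1C(=O)/C=C/C
F3 | step 8 | methyl oxalate of the tertiary alcohol F2 | COC(=O)C(=O)OC(C)(Cc1c(OC)c(OC)cc(OC)c1OC)[C@@H]1CCCC(C)(C)[C@H]1C(=O)/C=C/C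
F4 | step 8 | caesium oxalate of the tertiary alcohol F2 | [Cs+].[O-]C(=O)C(=O)OC(C)(Cc1c(OC)c(OC)cc(OC)c1OC)[C@@H]1CCCC(C)(C)[C@H]1C(=O)/C=C/C
F5 | step 10 | p-toluenesulfonylhydrazone of ketone 19 | COc1cc(OC)c(OC)c(C[C@@]2(C)[C@@H]3CCCC(C)(C)[C@H]3C(=NNS(=O)(=O)c4ccc(C)cc4)C[C@@H]2C)c1OC
F6 | step 5 | {(1S,2R)-6,6-dimethyl-2-[3-(2,3,5,6-tetramethoxyphenyl)prop-1-en-2-yl]cyclohexyl}methanol | C=C(Cc1c(OC)c(OC)cc(OC)c1OC)[C@@H]1CCCC(C)(C)[C@H]1CO
F7 | step 5 | {(1S,2R)-6,6-dimethyl-2-[3-(2,3,5,6-tetramethoxyphenyl)prop-1-en-2-yl]cyclohexyl}methyl (S)-2-methoxy-2-phenylacetate | C=C(Cc1c(OC)c(OC)cc(OC)c1OC)[C@@H]1CCCC(C)(C)[C@H]1COC(=O)[C@@H](OC)c1ccccc1
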